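- I decide to reckon one thing per flask: the share of the charge it turns over if its early rate simply holds.

| flask | solid substrate | reagent | temperature | remark | time |
|---|---|---|---|---|---|
| ash | 0.050 M | 4 equiv | −20 °C | run made earlier |  |
| alder | 0.075 M | 4 equiv | 5 °C | run made earlier |  |
| elm | 0.10 M | 6 equiv | −20 °C | run made earlier |  |
| violet | 0.10 M | 4.00 equiv |  | at 25 °C until 3.0 d, from then on at −15 °C | 6.0 d |
| amber | 0.10 M | 4.00 equiv |  | at −15 °C throughout | 2.0 d |

| run | time / d | target / % |
|---|---|---|
| ash | 6.00 | 5 |
| ash | 8.00 | 0 |
| ash | 12.0 | 4 |
| ash | 20.0 | 9 |
| ash | 30.0 | 12 |
| ash | 50.0 | 15 |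
| ash | 80.0 | 25 |
| alder | 3.00 | 30 |
| alder | 6.00 | 54 |
| alder | 8.00 | 61 |
| alder | 10.0 | 69 |
| alder | 15.0 | 75 |
| alder | 20.0 | 79 |
| elm | 6.00 | 3 |
| elm | 10.0 | 5 |
| elm | 20.0 | 11 |
| elm | 40.0 | 18 |
| elm | 80.0 | 37 |

(scatter of a reading: 2 percentage points)

- the winner by amount of target, in percent of the solid substrate charged; "neither" if no more than 2 percentage points parts them (violet / amber / neither)
- how much target is there at the end, in percent of the solid substrate charged: violet
- how much target is there at the end, in percent of the solid substrate charged: amber

- given per volume of solution although it is solid: solid substrate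
- the earlier runs were read with a standard deviation of 2 percentage points
- at the start none of the solid substrate is in solution
- what has only dissolved of solid substrate counts as not reacted

- At −20 °C, elm has made a factor of 2.96 more target in absolute terms than ash by 80.0 d, but elm differs from ash both in the loading of solid substrate and in [reagent], so that factor separates neither. I set elm aside and work from ash and alder, which hold the recipes' equivalents of reagent, assuming that the share of the charge turned over per day does not depend on the loading.
- Ash's last reading gives 0.00313 d⁻¹ of the charge at −20 °C.
- Alder's first reading against ash's last, at equal equivalents, gives a factor of 32.0 between −20 °C and 5 °C; I spread it evenly on a logarithmic scale.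
- Folded together, this gives 1.25% for amber: the turnover number D (a Damköhler number), which is the scaled early rate times the time, as a share of the charge.
- Violet's hot stage gives D = 4.80, far above amber's.
- Far below one, D is itself the yield, a small correction to nothing having happened. Above one, the early rate outruns the charge and D stops being an amount.
- Is one number enough? Alder reaches D = 2.00 at 20.0 d and reads 79%, flattening from 75%. So D shows that the curve bends, not how high it ends. I commit to violet as winner and to 1.25% for amber, but I give violet no firm height.
- The forecast says violet, with 80% for violet and 1.5% for amber, above my amber figure. It explains the levelling as “possibly from reversibility or reagent loss”.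
- The flasks give violet as winner, with 63.1% for violet and 1.15% for amber.

    starting material + reagent → target, rate k1*[starting material]*[reagent]^0.5 (k = 0.120 M⁻⁰·⁵ h⁻¹, Ea = 80.0 kJ mol⁻¹)
    reagent → decomposition product (k = 7.40 × 10⁻⁵ h⁻¹, Ea = 123 kJ mol⁻¹)
    reagent + target → over-reaction product (k = 0.0340 M⁻¹ h⁻¹, Ea = 86.0 kJ mol⁻¹)
    solid substrate ⇌ starting material, rate k4*(cs4 - [starting material]) while solid is left; crystals form when [starting material] > cs4 (solubility = 0.0710 M, k = 0.0590 h⁻¹)
    (constants at 25 °C)

- The temperature programme is the main reason the two flasks part: with that difference taken away, amber ends at 66.0% instead of 1.15%. Amber's 1.15% lies close to its D of 1.25%. A neighbour flask, amber repeated at 0 °C, has D = 10.0% and gives 8.52%. In violet, with D = 4.80, conversion of the solid substrate reaches 96.7%, yet target ends at 63.1%. The gap comes from reagent passing target on into over-reaction product: with that step taken away, violet ends at 97.0%.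

(The data are simulated from invented constants; the scatter is artificial.)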